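# Proposed total synthesis of the target (41) by one-carbon ring expansion of a trans-fused pyranone

## Analysis of the target

The target (41) consists of two bicyclic halves joined by a CH2–CH2 tether. The left half is a trans-fused perhydro-1-benzoxepine (numbering O1, C2 … C5a, C6 … C9a). Oxepane ring A (O1, C2 with two methyls, C3 carbinol, C4, C5, methyl-bearing quaternary C5a, C9a–O) is fused to cyclohexane ring B, which carries the tether on C6 and an axial-methyl, equatorial-hydroxyl carbinol at C7. The right half is a cis-fused octalone: ring C is a tetrasubstituted enone (methyl on the α-carbon, tether on the β-carbon), and ring D has a gem-dimethyl carbon next to one ring-fusion CH and a tertiary methyl carbinol next to the other. Five stereocentres lie on the left half and three on the right. Within each half they are locked by the ring fusion, but the tether carries no stereochemical information, so each half must be made enantiopure separately. The sensitive groups are the two tertiary alcohols (dehydration, and the ring B one closes a tetrahydrofuran as soon as the tether end becomes a leaving group), the enone whose γ-carbon is a ring-fusion CH (loss of the cis fusion through the dienol), and the cis fusion itself while a carbonyl sits next to it. The main difficulty is a seven-membered ether with a fully substituted carbon on oxygen, trans-fused onto a quaternary carbon; such a ring is hard to close directly. In addition, both methyl carbinols carry methyl on the more hindered face, which addition of a methyl nucleophile to the ketones would not give. The strategy rests on ring A: its sequence O1–C2(Me)2–C3(OH)–C4H2–C5H2–C5a differs from an easily closed 2,2-dimethyltetrahydropyran-3-one only by one CH2 between the carbinol carbon and the CH2 on C5a.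

## Retrosynthetic reasoning

**41 ← 40 ← 39.** After removal of two silyl ethers, the ring C enone is traced to the tertiary allylic alcohol 39 by an oxidative 1,3-transposition. The forward step moves oxygen from the tether-bearing carbon to the γ-carbon and the double bond in the other direction, so the enone can be made from a 1,2-adduct.

**39 ← 38 ← 28 + 35.** The bond between the tether CH2 and the enone β-carbon joins the halves without touching a stereocentre, so the cut is made there. The left half becomes the primary iodide 28 (used as organometallics 36 and 37). The right half becomes the epoxy enone 35, whose carbonyl carbon is the carbon that must receive the tether. The spiro-oxirane in 35 is a masked methyl carbinol, opened by hydride after the union (38 → 39), so the right half needs no protecting group.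

**35 ← 34 ← 33 ← 31 ← 29 + 30.** Both right-half carbinol oxygens must come from the open face, so the oxirane is traced to the exocyclic alkene 34 and this to the ene-dione 33. The ring C carbonyl of 33 comes from allylic oxidation of the cycloadduct 31. Ring C is cut at the two bonds formed in a [4+2] addition of diene 30 to enone 29, which sets the cis fusion and the whole carbon skeleton of the half in one step.

**28 ← 27 ← 25 ← 24 ← 23 ← 22.** The ring B methyl carbinol is made the same way as on the right: exocyclic alkene 23, oxirane 24, hydride opening to 25. The tertiary hydroxyl is then masked (27) before the primary position becomes a leaving group.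

**22 ← 20 ← 18 ← 17 ← 16.** The ring B ketone of 16 sits next to the quaternary carbon, one position away from where oxygen is needed. Cutting the C6–vinyl bond (enol triflate 17 to diene 18) and hydroborating puts carbon on C6, hydrogen on the face opposite the angular methyl and oxygen on C7 (20), which is then oxidised to 22.

**16 ← 15 ← 14 ← 13.** The ring A carbinol is traced to the oxepanone 13. A ketone flanked by a quaternary carbon and a CH2 is a good substrate for reagent-controlled reduction, so the configuration does not depend on the conformation of the seven-membered ring.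

**13 ← 10 + 11 (key disconnection).** The two bonds to the CH2 next to the ring A carbonyl are cut, giving the pyranone 10 and the one-carbon donor 11. A six-membered ether closes easily, and insertion of one carbon on the CH2 side of the ketone then sets the ring size. This avoids a direct seven-membered etherification.

**10 ← 9 ← 8 ← 7.** The O–CMe2 bond of the pyran is cut; forward, the ring hydroxyl of 7 opens the oxirane of 8 at its tertiary carbon. The ring-fusion C–O bond is not formed in this step, so the trans fusion must already be present in 7 as hydroxyl trans to the prenyl chain.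

**7 ← 6 ← 5 ← 4 ← 3 ← 1 + 2.** Desymmetrising reduction of dione 3 is expected to place hydroxyl cis to the prenyl group (4), which would lead to a cis-fused ether. That reduction is therefore used only to fix the quaternary carbon. After ketalisation (5) the carbinol is oxidised (6) and set again under catalyst control (7). Dione 3 comes from C-prenylation of 1 with 2.

## Alternatives that were turned down

**Alternative 1:** anionic oxy-Cope rearrangement to rings C and D.
- Disconnection and key step: the cut is the bond between the gem-dimethyl carbon of ring D and the neighbouring ring-fusion CH. The potassium alkoxide of the bridged precursor of A1 undergoes a [3,3] shift that forms this bond, breaks one bond of the bridged ring and unfolds it into the cis-fused bis-ketal ketone A1.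
- For: the cis fusion follows necessarily from the bridged geometry. The ring C oxygen is placed unambiguously, which is stronger than the allylic oxidation of step 23 here. The charge-accelerated shift runs at low temperature.
- Against: it does nothing for the oxepane, the hardest ring. A1 has an extra ketone on ring D that must be removed. Its silyloxymethyl handle means the tether must be completed by joining two sp3 CH2 groups or by an olefination next to the enone. The ring D methyl carbinol still has to be made with methyl on the concave face. The new bond forms at a fully substituted alkene terminus, and the bridged precursor takes several steps.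
- Comparison: A1 is better on ring C regiocontrol. The chosen route offers a four-step right half (35) and spends its key step on ring A.

**Alternative 2:** bis-epoxide cascade of an acyclic chain.
- Disconnection and key step: the O1–C2 bond of ring A, the C5a–C6 bond of ring B and the C7–O bond are cut together. On Lewis-acid activation of the precursor of A2, the inner oxirane oxygen attacks the CMe2 carbon of the terminal oxirane, the alkene opens the resulting epoxonium at its methyl-bearing carbon, and the ester carbonyl traps the tertiary cation. This gives the hydroxy lactone A2.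
- For: three bonds, two rings and all five left-half stereocentres form in one step, with chirality from two asymmetric epoxidations. The ring A carbinol arrives with the right configuration without a ketone reduction. The C7–O bond forms with methyl axial by anti addition, and the lactone protects the tertiary hydroxyl. This is clearly shorter than the 21 steps to 28.
- Against: everything depends on one cascade in which each cation has an escape: five-membered ether formation at the oxirane CH, early capture by the ester, proton loss, or 1,2-shifts. Endo-selective seven-membered ring formation of this kind is usually only moderate. Two of three trisubstituted alkenes must be epoxidised selectively and enantioselectively. The lactone carbonyl of A2 must later become the CH2 next to ring C.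
- Comparison: A2 is stronger on step and atom economy. The chosen strategy offers separate events that can each be corrected: ring closure, ring size by a single migration, and each stereocentre by its own reagent or substrate control.

**Alternative 3:** intramolecular Diels–Alder closure of rings C and D.
- Disconnection and key step: the ring-fusion CH–CH bond and the bond between the ring C CH2 and the neighbouring oxygen-bearing carbon are cut. The precursor of A3, a 1-silyloxy diene tethered through the gem-dimethyl chain to a vinyl ketone, cyclises to A3 with the protected left half already attached.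
- For: both right-half rings and the union of the halves are settled together. Regiochemistry is enforced by the tether and the cis fusion by endo addition. It avoids the hindered carbonyl addition of step 26 and the allylic oxidation of step 23, and is stronger on those two points.
- Against: the new stereocentres form two freely rotating CH2 groups away from the only resident chirality, so neither diene face is preferred and a near-equal diastereomer mixture is expected. The diene is 2,3-disubstituted and bonds at a terminus next to a quaternary carbon, and it must be built with defined geometry on the advanced left half. A3 still needs the ring D methyl carbinol (methyl would add from the wrong face) and oxidation of ring C.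
- Comparison: A3 is the most convergent in bond formation. The chosen route makes the right half separately under catalyst control and joins the halves by a step whose only new stereocentre is erased.

Key step: step 8

## Route

Assumption: in step 22 the (S)-configured oxazaborolidinium catalyst is taken to expose the enone face that gives the (4aR,8aS) adduct; if the opposite sense is found, the (R)-catalyst is used and nothing else changes.

Step 1
Reactants: 1 2-methylcyclohexane-1,3-dione; 2 1-bromo-3-methylbut-2-ene
Product: 3 2-methyl-2-(3-methylbut-2-en-1-yl)cyclohexane-1,3-dione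
Conditions: KOH (1 M aq.), 2 (1.3 equiv), rt → 50 °C
Reagents that add atoms: none
Why: C-alkylation of the dione enolate by the allylic bromide (SN2); water keeps the enolate oxygens hydrogen-bonded and favours attack through carbon, and any O-prenyl enol ether is hydrolysed back to 1 by an acid wash.

Step 2
Reactants: 3 2-methyl-2-(3-methylbut-2-en-1-yl)cyclohexane-1,3-dione
Product: 4 (2R,3R)-3-hydroxy-2-methyl-2-(3-methylbut-2-en-1-yl)cyclohexan-1-one
Conditions: (S)-1-methyl-3,3-diphenylhexahydropyrrolo[1,2-c][1,3,2]oxazaborole (20 mol %), catecholborane (1.0 equiv), toluene, −78 °C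
Reagents that add atoms: none
Why: Corey–Bakshi–Shibata reduction used as a desymmetrisation: the catalyst reads the quaternary carbon as the large group and should give the 3R carbinol, and hydride should enter anti to the bulkier prenyl group, so hydroxyl lies cis to prenyl and the quaternary carbon is R. Catecholborane spares the alkene. The minor diastereomer is removed here because step 4 would turn it into the antipode of 6.

Step 3
Reactants: 4 (2R,3R)-3-hydroxy-2-methyl-2-(3-methylbut-2-en-1-yl)cyclohexan-1-one
Product: 5 (6R,7R)-6-methyl-6-(3-methylbut-2-en-1-yl)-1,4-dioxaspiro[4.5]decan-7-ol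
Conditions: ethylene glycol, HC(OEt)3, p-toluenesulfonic acid monohydrate (5 mol %), CH2Cl2, rt
Reagents that add atoms: ethylene glycol, OCCO
Why: acid-catalysed ketalisation of the remaining ketone with the orthoformate as water scavenger; the β-hydroxy ketone cannot eliminate because its α-carbon is quaternary.

Step 4
Reactants: 5 (6R,7R)-6-methyl-6-(3-methylbut-2-en-1-yl)-1,4-dioxaspiro[4.5]decan-7-ol
Product: 6 (6R)-6-methyl-6-(3-methylbut-2-en-1-yl)-1,4-dioxaspiro[4.5]decan-7-one
Conditions: Dess–Martin periodinane, NaHCO3, CH2Cl2, rt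
Reagents that add atoms: none
Why: Dess–Martin oxidation removes the carbinol that the desymmetrisation placed cis to the prenyl chain; the chirality now rests on the quaternary carbon alone.

Step 5
Reactants: 6 (6R)-6-methyl-6-(3-methylbut-2-en-1-yl)-1,4-dioxaspiro[4.5]decan-7-one
Product: 7 (6R,7S)-6-methyl-6-(3-methylbut-2-en-1-yl)-1,4-dioxaspiro[4.5]decan-7-ol
Conditions: (R)-1-methyl-3,3-diphenylhexahydropyrrolo[1,2-c][1,3,2]oxazaborole (20 mol %), catecholborane (1.5 equiv), toluene, −78 → −40 °C
Reagents that add atoms: none
Why: second Corey–Bakshi–Shibata reduction, now catalyst-controlled at the carbinol: with the quaternary carbon as large and CH2 as small group the (R)-catalyst should give 7S, hydroxyl cis to methyl and trans to the prenyl chain, as a trans-fused ring requires.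

Step 6
Reactants: 7 (6R,7S)-6-methyl-6-(3-methylbut-2-en-1-yl)-1,4-dioxaspiro[4.5]decan-7-ol
Product: 9 (4aR,8aS)-2,2,4a-trimethyloctahydrospiro[chromene-5,2'-[1,3]dioxolan]-3-ol (both C3 epimers), via epoxy alcohol 8 (not isolated)
Conditions: mCPBA, NaHCO3, CH2Cl2, 0 °C; then camphor-10-sulfonic acid (10 mol %), 0 °C → rt
Reagents that add atoms: 3-chloroperoxybenzoic acid (mCPBA), OOC(=O)c1cccc(Cl)c1
Why: Prilezhaev epoxidation, then acid-catalysed intramolecular oxirane opening: the hydroxyl attacks the tertiary oxirane carbon (6-endo), because the 5-exo mode would build a strained trans-fused tetrahydrofuran across the quaternary carbon. The ring-fusion C–O bond is not touched, so the trans relationship of 7 is carried over, and both oxirane epimers converge in step 7.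

Step 7
Reactants: 9 (4aR,8aS)-2,2,4a-trimethyloctahydrospiro[chromene-5,2'-[1,3]dioxolan]-3-ol
Product: 10 (4aR,8aS)-2,2,4a-trimethylhexahydrospiro[chromene-5,2'-[1,3]dioxolan]-3(2H)-one
Conditions: Dess–Martin periodinane, NaHCO3, CH2Cl2, rt
Reagents that add atoms: none
Why: alcohol oxidation; both C3 epimers give one ketone and no stereocentre is touched.

Step 8
Reactants: 10 (4aR,8aS)-2,2,4a-trimethylhexahydrospiro[chromene-5,2'-[1,3]dioxolan]-3(2H)-one; 11 trimethylsilyldiazomethane
Product: 13 (5aR,9aS)-2,2,5a-trimethyloctahydrospiro[1-benzoxepine-6,2'-[1,3]dioxolan]-3(2H)-one, via alpha-silyl ketone 12 (not isolated)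
Conditions: 11 (1.5 equiv), BF3·OEt2 (1.2 equiv), CH2Cl2, −78 °C; then K2CO3, MeOH, rt
Reagents that add atoms: none
Why: BF3 activates the pyranone carbonyl, the diazo carbon of 11 adds to it, and in the resulting diazonium betaine a ring carbon shifts to the diazo carbon as N2 leaves, inserting CH(SiMe3) next to the carbonyl. The closest known reaction type is the Lewis-acid-promoted homologation of cyclic ether ketones with this diazoalkane (a Tiffeneau–Demjanov-type ring expansion). The oxepane is formed by 1,2-shift ring enlargement of the six-membered ether, not by a cyclisation, so no closure mode is at stake. No lasting stereocentre is created: the silyl-bearing carbon of 12 becomes CH2 on methanolysis, and the trans fusion of 10 is a spectator. The step needs migration of the C4 methylene and not of the oxygen-bearing C2. Two features of 10 should secure this: the ring oxygen makes C2 electron-poor and lowers its migratory aptitude, and the Me3Si group avoids the gem-dimethyl side in the betaine. The α-silyl ketone 12 is too hindered for a second insertion, and the dioxolane should survive BF3 at −78 °C.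

Step 9
Reactants: 13 (5aR,9aS)-2,2,5a-trimethyloctahydrospiro[1-benzoxepine-6,2'-[1,3]dioxolan]-3(2H)-one
Product: 14 (3S,5aR,9aS)-2,2,5a-trimethyloctahydrospiro[1-benzoxepine-6,2'-[1,3]dioxolan]-3-ol
Conditions: (R)-1-methyl-3,3-diphenylhexahydropyrrolo[1,2-c][1,3,2]oxazaborole (20 mol %), BH3·SMe2 (0.7 equiv), THF, −20 °C
Reagents that add atoms: none
Why: Corey–Bakshi–Shibata reduction with the CMe2–O carbon as large and CH2 as small group; the (R)-catalyst should make C3 S as in the target, independent of the weak facial bias of the flexible seven-membered ring.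

Step 10
Reactants: 14 (3S,5aR,9aS)-2,2,5a-trimethyloctahydrospiro[1-benzoxepine-6,2'-[1,3]dioxolan]-3-ol
Product: 15 tert-butyldimethylsilyl ether of 14
Conditions: t-BuMe2SiOTf, 2,6-lutidine, CH2Cl2, −78 → 0 °C
Reagents that add atoms: tert-butyldimethylsilyl trifluoromethanesulfonate, CC(C)(C)[Si](C)(C)OS(=O)(=O)C(F)(F)F
Why: silylation of the hindered secondary alcohol with the silyl triflate; this ether should survive every step up to the final fluoride treatment.

Step 11
Reactants: 15 tert-butyldimethylsilyl ether of 14
Product: 16 (3S,5aR,9aS)-3-[(tert-butyldimethylsilyl)oxy]-2,2,5a-trimethyloctahydro-1-benzoxepin-6(2H)-one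
Conditions: pyridinium p-toluenesulfonate, acetone/H2O (10:1), 55 °C
Reagents that add atoms: water, O
Why: mild acid-catalysed ketal hydrolysis unveils the ring B ketone and leaves the secondary silyl ether in place.

Step 12
Reactants: 16 (3S,5aR,9aS)-3-[(tert-butyldimethylsilyl)oxy]-2,2,5a-trimethyloctahydro-1-benzoxepin-6(2H)-one
Product: 17 (3S,5aR,9aS)-3-[(tert-butyldimethylsilyl)oxy]-2,2,5a-trimethyl-2,3,4,5,5a,8,9,9a-octahydro-1-benzoxepin-6-yl trifluoromethanesulfonate
Conditions: KN(SiMe3)2 added to 16 and PhNTf2, THF, −78 °C
Reagents that add atoms: N-phenylbis(trifluoromethanesulfonimide), O=S(=O)(N(c1ccccc1)S(=O)(=O)C(F)(F)F)C(F)(F)F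
Why: enol triflate formation with in-situ trapping; C5a is quaternary, so the ketone can enolise only toward C7 and one regioisomer forms.

Step 13
Reactants: 17 enol triflate
Product: 18 tert-butyl{[(3S,5aS,9aS)-6-ethenyl-2,2,5a-trimethyl-2,3,4,5,5a,8,9,9a-octahydro-1-benzoxepin-3-yl]oxy}dimethylsilane
Conditions: tributyl(vinyl)stannane, Pd(PPh3)4 (5 mol %, zerovalent palladium), LiCl, THF, 65 °C
Reagents that add atoms: tributyl(vinyl)stannane, C=C[Sn](CCCC)(CCCC)CCCC
Why: Stille cross-coupling of the alkenyl triflate with the small vinyl partner; LiCl assists the triflate complex of palladium.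

Step 14
Reactants: 18 diene
Product: 20 (3S,5aS,6S,7S,9aS)-3-[(tert-butyldimethylsilyl)oxy]-6-(2-hydroxyethyl)-2,2,5a-trimethyldecahydro-1-benzoxepin-7-ol, via bis-borane 19 (not isolated)
Conditions: 9-BBN (1.1 equiv), THF, 0 °C → rt; then BH3·THF (2 equiv), 0 °C → rt; then NaOH (3 M), H2O2 (30 %), 0 °C → rt
Reagents that add atoms: hydrogen peroxide, OO
Why: hydroboration–oxidation twice: 9-BBN takes the terminal vinyl group at its end carbon, then borane adds syn to the trisubstituted ring alkene from the face opposite the axial C5a methyl. This puts H on C6 anti to that methyl (equatorial side chain) and boron on C7, whose configuration is irrelevant.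

Step 15
Reactants: 20 diol
Product: 21 2-[(3S,5aS,6S,7S,9aS)-3-[(tert-butyldimethylsilyl)oxy]-7-hydroxy-2,2,5a-trimethyldecahydro-1-benzoxepin-6-yl]ethyl 2,2-dimethylpropanoate
Conditions: pivaloyl chloride (1.1 equiv), pyridine, CH2Cl2, 0 °C
Reagents that add atoms: pivaloyl chloride, CC(C)(C)C(=O)Cl
Why: the bulky acid chloride acylates the primary alcohol selectively over the hindered secondary one.

Step 16
Reactants: 21 hydroxy pivalate
Product: 22 2-[(3S,5aS,6S,9aS)-3-[(tert-butyldimethylsilyl)oxy]-2,2,5a-trimethyl-7-oxodecahydro-1-benzoxepin-6-yl]ethyl 2,2-dimethylpropanoate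
Conditions: Dess–Martin periodinane, NaHCO3, CH2Cl2, rt
Reagents that add atoms: none
Why: oxidation of the secondary alcohol; C6, now α to the ketone, already has the thermodynamically preferred equatorial side chain, so epimerisation can only help.

Step 17
Reactants: 22 keto pivalate
Product: 23 2-[(3S,5aS,6R,9aS)-3-[(tert-butyldimethylsilyl)oxy]-2,2,5a-trimethyl-7-methylidenedecahydro-1-benzoxepin-6-yl]ethyl 2,2-dimethylpropanoate
Conditions: Ph3PCH3Br, KOt-Bu, THF, 0 °C → rt
Reagents that add atoms: methyltriphenylphosphonium bromide, C[P+](c1ccccc1)(c1ccccc1)c1ccccc1.[Br-]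
Why: Wittig methylenation of the ketone; the hindered pivalate is not attacked by the ylide.

Step 18
Reactants: 23 exocyclic alkene
Product: 24 2-[(3S,5aS,6S,7S,9aS)-3-[(tert-butyldimethylsilyl)oxy]-2,2,5a-trimethyloctahydro-2H-spiro[1-benzoxepine-7,2'-oxiran]-6-yl]ethyl 2,2-dimethylpropanoate
Conditions: mCPBA, NaHCO3, CH2Cl2, 0 °C
Reagents that add atoms: 3-chloroperoxybenzoic acid (mCPBA), OOC(=O)c1cccc(Cl)c1
Why: Prilezhaev epoxidation from the equatorial side, because the axial trajectory is blocked by the 1,3-diaxial C5a methyl; the oxirane oxygen ends equatorial and its CH2 axial.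

Step 19
Reactants: 24 spiro-oxirane
Product: 25 (3S,5aS,6S,7S,9aS)-3-[(tert-butyldimethylsilyl)oxy]-6-(2-hydroxyethyl)-2,2,5a,7-tetramethyldecahydro-1-benzoxepin-7-ol
Conditions: LiAlH4, THF, 0 °C → rt
Reagents that add atoms: none
Why: hydride opens the oxirane at its CH2 (SN2), turning the axial CH2 into the axial methyl beside an equatorial tertiary hydroxyl; the same reagent cleaves the pivalate.

Step 20
Reactants: 25 diol
Product: 27 2-[(3S,5aS,6S,7S,9aS)-3-[(tert-butyldimethylsilyl)oxy]-2,2,5a,7-tetramethyl-7-[(triethylsilyl)oxy]decahydro-1-benzoxepin-6-yl]ethan-1-ol, via bis-triethylsilyl ether 26 (not isolated)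
Conditions: Et3SiOTf (2.5 equiv), 2,6-lutidine, CH2Cl2, −78 → 0 °C; then MeOH, camphor-10-sulfonic acid (excess over lutidine), 0 °C
Reagents that add atoms: triethylsilyl trifluoromethanesulfonate, CC[Si](CC)(CC)OS(=O)(=O)C(F)(F)F
Why: exhaustive silylation, then selective acid methanolysis of the much more labile primary triethylsilyl ether; the tertiary hydroxyl must be masked because it would close a tetrahydrofuran once the primary carbon carries a leaving group.

Step 21
Reactants: 27 primary alcohol
Product: 28 tert-butyl{[(3S,5aS,6S,7S,9aS)-6-(2-iodoethyl)-2,2,5a,7-tetramethyl-7-[(triethylsilyl)oxy]decahydro-1-benzoxepin-3-yl]oxy}dimethylsilane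
Conditions: I2, PPh3, imidazole, CH2Cl2, 0 °C
Reagents that add atoms: iodine, II
Why: Appel-type iodination; iodide displaces the primary alkoxyphosphonium ion (SN2).

Step 22
Reactants: 29 4,4-dimethylcyclohex-2-en-1-one; 30 2-methylbuta-1,3-diene
Product: 31 (4aR,8aS)-4,4,6-trimethyl-3,4,4a,5,8,8a-hexahydronaphthalen-1(2H)-one
Conditions: (S)-3,3-diphenyl-1-(2-methylphenyl)hexahydropyrrolo[1,2-c][1,3,2]oxazaborole (20 mol %), AlBr3 (16 mol %), 30 (5 equiv), CH2Cl2, −20 °C → rt
Reagents that add atoms: none
Why: catalytic enantioselective Diels–Alder reaction of a cyclic enone activated by a chiral oxazaborolidinium Lewis acid: suprafacial addition fixes the cis fusion, the 2-methyl group of the diene directs its C1 to the enone β-carbon (para adduct), and the catalyst selects the enone face.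

Step 23
Reactants: 31 cis-octalone
Product: 33 (4aR,8aS)-4,4,6-trimethyl-3,4,4a,8a-tetrahydronaphthalene-1,5(2H,8H)-dione, via allylic alcohol 32 (not isolated)
Conditions: SeO2 (0.5 equiv), t-BuOOH, CH2Cl2, rt; then Dess–Martin periodinane, NaHCO3, CH2Cl2, rt
Reagents that add atoms: selenium dioxide, O=[Se]=O; tert-butyl hydroperoxide, CC(C)(C)OO
Why: selenium dioxide allylic oxidation (ene reaction, then [2,3]-sigmatropic shift) delivers oxygen to the ring CH2 on the more substituted end of the trisubstituted alkene (C5) and returns the double bond to its place. Dess–Martin oxidation then converges the alcohol and any enone already formed.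

Step 24
Reactants: 33 ene-dione
Product: 34 (4aS,8aR)-2,8,8-trimethyl-5-methylidene-4a,5,6,7,8,8a-hexahydronaphthalen-1(4H)-one
Conditions: Zn, CH2Br2, TiCl4, THF/CH2Cl2, 0 °C → rt
Reagents that add atoms: dibromomethane, BrCBr
Why: Takai–Lombardo methylenation is non-basic, so the epimerisable ring-fusion centres stay cis, and it selects the saturated ketone over the conjugated, more hindered enone carbonyl.

Step 25
Reactants: 34 methylene enone
Product: 35 (4aS,5S,8aR)-2,8,8-trimethyl-4a,6,7,8a-tetrahydro-4H-spiro[naphthalene-5,2'-oxiran]-1(8H)-one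
Conditions: mCPBA, NaHCO3, CH2Cl2, 0 °C
Reagents that add atoms: 3-chloroperoxybenzoic acid (mCPBA), OOC(=O)c1cccc(Cl)c1
Why: Prilezhaev epoxidation of the electron-rich exocyclic alkene only; the reagent comes from the convex face (the side of the ring-fusion hydrogens) because the other face is covered by the axial ring C carbon, so the oxirane oxygen lies cis to those hydrogens.

Step 26
Reactants: 28 iodide; 35 epoxy enone
Product: 38 tertiary allylic alcohol from 1,2-addition (both carbinol epimers), via alkyllithium 36 (not isolated), via alkylcerium dichloride 37 (not isolated)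
Conditions: t-BuLi (2.1 equiv), Et2O/pentane, −78 °C; CeCl3, THF, −78 °C; then 35 (1.3 equiv), −78 → −40 °C
Reagents that add atoms: none
Why: iodine–lithium exchange, transmetalation to the less basic organocerium reagent and 1,2-addition to the hindered enone carbonyl. The new carbinol centre is erased in step 28, so its configuration does not matter, and the oxirane is inert at this temperature.

Step 27
Reactants: 38 tertiary allylic alcohol
Product: 39 diol with the ring D methyl carbinol
Conditions: LiAlH4, THF, 0 °C → rt
Reagents that add atoms: none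
Why: hydride opens the spiro-oxirane at CH2 (SN2), giving the ring D methyl carbinol with hydroxyl cis to the ring-fusion hydrogens; the tertiary allylic alcohol and the silyl ethers are unaffected.

Step 28
Reactants: 39 diol
Product: 40 bis-silyl ether of the target
Conditions: pyridinium chlorochromate ([C5H5NH][CrO3Cl]), NaOAc, 4 Å molecular sieves, CH2Cl2, rt
Reagents that add atoms: pyridinium chlorochromate, [O-][Cr](=O)(=O)Cl.c1cc[nH+]cc1
Why: Babler–Dauben oxidative transposition: the chromate ester of the tertiary allylic alcohol undergoes a [3,3] shift to the secondary allylic chromate, which is oxidised to the enone. The carbonyl moves to the γ-carbon and the double bond to the tether-bearing carbon; the saturated tertiary alcohol cannot be oxidised.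

Step 29
Reactants: 40 bis-silyl ether of the target
Product: 41 target
Conditions: HF·pyridine, THF, 0 °C → rt
Reagents that add atoms: none
Why: fluoride-mediated cleavage of both silyl ethers under mildly acidic conditions that should neither dehydrate the tertiary alcohols nor move the enone.

## Compound list

1 | 2-methylcyclohexane-1,3-dione | CC1C(=O)CCCC1=O | starting material
2 | 1-bromo-3-methylbut-2-ene | CC(C)=CCBr | starting material
3 | 2-methyl-2-(3-methylbut-2-en-1-yl)cyclohexane-1,3-dione | CC(C)=CCC1(C)C(=O)CCCC1=O | intermediate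
4 | (2R,3R)-3-hydroxy-2-methyl-2-(3-methylbut-2-en-1-yl)cyclohexan-1-one (OH cis to prenyl) | O=C1CCC[C@@H](O)[C@@]1(C)CC=C(C)C | intermediate
5 | (6R,7R)-6-methyl-6-(3-methylbut-2-en-1-yl)-1,4-dioxaspiro[4.5]decan-7-ol | C12(OCCO2)CCC[C@@H](O)[C@@]1(C)CC=C(C)C | intermediate
6 | (6R)-6-methyl-6-(3-methylbut-2-en-1-yl)-1,4-dioxaspiro[4.5]decan-7-one | C12(OCCO2)CCCC(=O)[C@@]1(C)CC=C(C)C | intermediate
7 | (6R,7S)-6-methyl-6-(3-methylbut-2-en-1-yl)-1,4-dioxaspiro[4.5]decan-7-ol (OH trans to prenyl) | C12(OCCO2)CCC[C@H](O)[C@@]1(C)CC=C(C)C | intermediate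
8 | (6R,7S)-6-[(3,3-dimethyloxiran-2-yl)methyl]-6-methyl-1,4-dioxaspiro[4.5]decan-7-ol (both oxirane epimers) | C12(OCCO2)CCC[C@H](O)[C@@]1(C)CC3OC3(C)C | intermediate (not isolated)
9 | (4aR,8aS)-2,2,4a-trimethyloctahydrospiro[chromene-5,2'-[1,3]dioxolan]-3-ol (trans-fused, both C3 epimers) | O1CCOC12[C@]3(C)CC(O)C(C)(C)O[C@H]3CCC2 | intermediate
10 | (4aR,8aS)-2,2,4a-trimethylhexahydrospiro[chromene-5,2'-[1,3]dioxolan]-3(2H)-one (trans-fused pyranone ketal) | O1CCOC12[C@]3(C)CC(=O)C(C)(C)O[C@H]3CCC2 | intermediate
11 | trimethylsilyldiazomethane | C[Si](C)(C)C=[N+]=[N-] | starting material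
12 | (5aR,9aS)-2,2,5a-trimethyl-4-(trimethylsilyl)octahydrospiro[1-benzoxepine-6,2'-[1,3]dioxolan]-3(2H)-one | O1CCOC12[C@]3(C)CC([Si](C)(C)C)C(=O)C(C)(C)O[C@H]3CCC2 | intermediate (not isolated)
13 | (5aR,9aS)-2,2,5a-trimethyloctahydrospiro[1-benzoxepine-6,2'-[1,3]dioxolan]-3(2H)-one (trans-fused oxepanone ketal) | O1CCOC12[C@]3(C)CCC(=O)C(C)(C)O[C@H]3CCC2 | intermediate
14 | (3S,5aR,9aS)-2,2,5a-trimethyloctahydrospiro[1-benzoxepine-6,2'-[1,3]dioxolan]-3-ol | O1CCOC12[C@]3(C)CC[C@H](O)C(C)(C)O[C@H]3CCC2 | intermediate
15 | tert-butyl(dimethyl){[(3S,5aR,9aS)-2,2,5a-trimethyloctahydrospiro[1-benzoxepine-6,2'-[1,3]dioxolan]-3-yl]oxy}silane | O1CCOC12[C@]3(C)CC[C@H](O[Si](C)(C)C(C)(C)C)C(C)(C)O[C@H]3CCC2 | intermediate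
16 | (3S,5aR,9aS)-3-[(tert-butyldimethylsilyl)oxy]-2,2,5a-trimethyloctahydro-1-benzoxepin-6(2H)-one | O=C1[C@]2(C)CC[C@H](O[Si](C)(C)C(C)(C)C)C(C)(C)O[C@H]2CCC1 | intermediate
17 | (3S,5aR,9aS)-3-[(tert-butyldimethylsilyl)oxy]-2,2,5a-trimethyl-2,3,4,5,5a,8,9,9a-octahydro-1-benzoxepin-6-yl trifluoromethanesulfonate | C1(OS(=O)(=O)C(F)(F)F)[C@]2(C)CC[C@H](O[Si](C)(C)C(C)(C)C)C(C)(C)O[C@H]2CCC=1 | intermediate
18 | tert-butyl{[(3S,5aS,9aS)-6-ethenyl-2,2,5a-trimethyl-2,3,4,5,5a,8,9,9a-octahydro-1-benzoxepin-3-yl]oxy}dimethylsilane | C1(C=C)[C@]2(C)CC[C@H](O[Si](C)(C)C(C)(C)C)C(C)(C)O[C@H]2CCC=1 | intermediate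
19 | 9-{2-[(3S,5aS,6R,7S,9aS)-7-boranyl-3-[(tert-butyldimethylsilyl)oxy]-2,2,5a-trimethyldecahydro-1-benzoxepin-6-yl]ethyl}-9-borabicyclo[3.3.1]nonane | C1CCC2CCCC1B2CC[C@H]3[C@]4(C)CC[C@H](O[Si](C)(C)C(C)(C)C)C(C)(C)O[C@H]4CC[C@@H]3B | intermediate (not isolated)
20 | (3S,5aS,6S,7S,9aS)-3-[(tert-butyldimethylsilyl)oxy]-6-(2-hydroxyethyl)-2,2,5a-trimethyldecahydro-1-benzoxepin-7-ol | OCC[C@H]1[C@]2(C)CC[C@H](O[Si](C)(C)C(C)(C)C)C(C)(C)O[C@H]2CC[C@@H]1O | intermediate
21 | 2-[(3S,5aS,6S,7S,9aS)-3-[(tert-butyldimethylsilyl)oxy]-7-hydroxy-2,2,5a-trimethyldecahydro-1-benzoxepin-6-yl]ethyl 2,2-dimethylpropanoate | CC(C)(C)C(=O)OCC[C@H]1[C@]2(C)CC[C@H](O[Si](C)(C)C(C)(C)C)C(C)(C)O[C@H]2CC[C@@H]1O | intermediate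
22 | 2-[(3S,5aS,6S,9aS)-3-[(tert-butyldimethylsilyl)oxy]-2,2,5a-trimethyl-7-oxodecahydro-1-benzoxepin-6-yl]ethyl 2,2-dimethylpropanoate | CC(C)(C)C(=O)OCC[C@H]1[C@]2(C)CC[C@H](O[Si](C)(C)C(C)(C)C)C(C)(C)O[C@H]2CCC1=O | intermediate
23 | 2-[(3S,5aS,6R,9aS)-3-[(tert-butyldimethylsilyl)oxy]-2,2,5a-trimethyl-7-methylidenedecahydro-1-benzoxepin-6-yl]ethyl 2,2-dimethylpropanoate | CC(C)(C)C(=O)OCC[C@H]1[C@]2(C)CC[C@H](O[Si](C)(C)C(C)(C)C)C(C)(C)O[C@H]2CCC1=C | intermediate
24 | 2-[(3S,5aS,6S,7S,9aS)-3-[(tert-butyldimethylsilyl)oxy]-2,2,5a-trimethyloctahydro-2H-spiro[1-benzoxepine-7,2'-oxiran]-6-yl]ethyl 2,2-dimethylpropanoate (oxirane oxygen trans to the C5a methyl) | CC(C)(C)C(=O)OCC[C@H]1[C@]2(C)CC[C@H](O[Si](C)(C)C(C)(C)C)C(C)(C)O[C@H]2CC[C@@]13CO3 | intermediate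
25 | (3S,5aS,6S,7S,9aS)-3-[(tert-butyldimethylsilyl)oxy]-6-(2-hydroxyethyl)-2,2,5a,7-tetramethyldecahydro-1-benzoxepin-7-ol | OCC[C@H]1[C@]2(C)CC[C@H](O[Si](C)(C)C(C)(C)C)C(C)(C)O[C@H]2CC[C@]1(C)O | intermediate
26 | bis(triethylsilyl) ether of 25 (primary and tertiary oxygen) | CC[Si](CC)(CC)OCC[C@H]1[C@]2(C)CC[C@H](O[Si](C)(C)C(C)(C)C)C(C)(C)O[C@H]2CC[C@]1(C)O[Si](CC)(CC)CC | intermediate (not isolated)
27 | 2-[(3S,5aS,6S,7S,9aS)-3-[(tert-butyldimethylsilyl)oxy]-2,2,5a,7-tetramethyl-7-[(triethylsilyl)oxy]decahydro-1-benzoxepin-6-yl]ethan-1-ol | OCC[C@H]1[C@]2(C)CC[C@H](O[Si](C)(C)C(C)(C)C)C(C)(C)O[C@H]2CC[C@]1(C)O[Si](CC)(CC)CC | intermediate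
28 | tert-butyl{[(3S,5aS,6S,7S,9aS)-6-(2-iodoethyl)-2,2,5a,7-tetramethyl-7-[(triethylsilyl)oxy]decahydro-1-benzoxepin-3-yl]oxy}dimethylsilane | ICC[C@H]1[C@]2(C)CC[C@H](O[Si](C)(C)C(C)(C)C)C(C)(C)O[C@H]2CC[C@]1(C)O[Si](CC)(CC)CC | intermediate
29 | 4,4-dimethylcyclohex-2-en-1-one | CC1(C)CCC(=O)C=C1 | starting material
30 | 2-methylbuta-1,3-diene | CC(=C)C=C | starting material
31 | (4aR,8aS)-4,4,6-trimethyl-3,4,4a,5,8,8a-hexahydronaphthalen-1(2H)-one (cis-fused) | CC=1C[C@@H]2[C@H](CC=1)C(=O)CCC2(C)C | intermediate
32 | (4aR,8aS)-5-hydroxy-4,4,6-trimethyl-3,4,4a,5,8,8a-hexahydronaphthalen-1(2H)-one (both C5 epimers) | CC=1C(O)[C@@H]2[C@H](CC=1)C(=O)CCC2(C)C | intermediate (not isolated)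
33 | (4aR,8aS)-4,4,6-trimethyl-3,4,4a,8a-tetrahydronaphthalene-1,5(2H,8H)-dione | CC=1C(=O)[C@@H]2[C@H](CC=1)C(=O)CCC2(C)C | intermediate
34 | (4aS,8aR)-2,8,8-trimethyl-5-methylidene-4a,5,6,7,8,8a-hexahydronaphthalen-1(4H)-one | CC=1C(=O)[C@@H]2[C@H](CC=1)C(=C)CCC2(C)C | intermediate
35 | (4aS,5S,8aR)-2,8,8-trimethyl-4a,6,7,8a-tetrahydro-4H-spiro[naphthalene-5,2'-oxiran]-1(8H)-one (oxirane oxygen cis to the ring-fusion hydrogens) | CC=1C(=O)[C@@H]2[C@H](CC=1)[C@]3(CO3)CCC2(C)C | intermediate
36 | {2-[(3S,5aS,6S,7S,9aS)-3-[(tert-butyldimethylsilyl)oxy]-2,2,5a,7-tetramethyl-7-[(triethylsilyl)oxy]decahydro-1-benzoxepin-6-yl]ethyl}lithium | [Li]CC[C@H]1[C@]2(C)CC[C@H](O[Si](C)(C)C(C)(C)C)C(C)(C)O[C@H]2CC[C@]1(C)O[Si](CC)(CC)CC | intermediate (not isolated)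
37 | dichloro{2-[(3S,5aS,6S,7S,9aS)-3-[(tert-butyldimethylsilyl)oxy]-2,2,5a,7-tetramethyl-7-[(triethylsilyl)oxy]decahydro-1-benzoxepin-6-yl]ethyl}cerium | Cl[Ce](Cl)CC[C@H]1[C@]2(C)CC[C@H](O[Si](C)(C)C(C)(C)C)C(C)(C)O[C@H]2CC[C@]1(C)O[Si](CC)(CC)CC | intermediate (not isolated)
38 | 1,2-adduct of 37 and 35: tertiary allylic alcohol at the former enone carbonyl (both epimers), spiro-oxirane retained | CC=1C(O)(CC[C@H]4[C@]5(C)CC[C@H](O[Si](C)(C)C(C)(C)C)C(C)(C)O[C@H]5CC[C@]4(C)O[Si](CC)(CC)CC)[C@@H]2[C@H](CC=1)[C@]3(CO3)CCC2(C)C | intermediate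
39 | diol from 38: tertiary allylic alcohol plus ring D methyl carbinol (hydroxyl cis to the ring-fusion hydrogens) | CC=1C(O)(CC[C@H]4[C@]5(C)CC[C@H](O[Si](C)(C)C(C)(C)C)C(C)(C)O[C@H]5CC[C@]4(C)O[Si](CC)(CC)CC)[C@@H]2[C@H](CC=1)[C@@](C)(O)CCC2(C)C | intermediate
40 | bis-silyl ether of the target (tert-butyldimethylsilyl on the oxepane oxygen, triethylsilyl on the ring B tertiary oxygen) | CC1=C(CC[C@H]2[C@]3(C)CC[C@H](O[Si](C)(C)C(C)(C)C)C(C)(C)O[C@H]3CC[C@]2(C)O[Si](CC)(CC)CC)[C@@H]2[C@H](CC1=O)[C@@](C)(O)CCC2(C)C | intermediate
41 | target | CC1=C(CC[C@H]2[C@]3(C)CC[C@H](O)C(C)(C)O[C@H]3CC[C@]2(C)O)[C@@H]2[C@H](CC1=O)[C@@](C)(O)CCC2(C)C | target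

## Step count and least certain steps

Total: 29 steps. Longest linear sequence: 25 steps (steps 1–21 and 26–29). The right half takes 4 steps (22–25).

**Step 8 (key step).** The wrong ring carbon may migrate: if the oxygen-bearing quaternary carbon shifts, the carbonyl ends up one position away from the gem-dimethyl carbon. The Lewis acid may also open the dioxolane, or the betaine may collapse to a spiro-oxirane instead of rearranging. Fallback, from 10 back to 13, with the regiochemistry fixed by enolisation (C2 has no hydrogen):
- 10 is converted with Me3SiOTf and Et3N into the silyl enol ether F1.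
- Simmons–Smith cyclopropanation (Et2Zn, CH2I2) gives the siloxycyclopropane F2.
- Saegusa–Ito ring expansion (FeCl3 in DMF, then NaOAc) opens the internal cyclopropane bond to the oxepenone F3.
- Hydrogenation (H2, Pd/C) gives 13.

**Step 22.** The cycloaddition may stall at the β-carbon next to the gem-dimethyl group. The enantioselectivity may be low or of the opposite sense, the meta regioisomer may form, or the Lewis acid may epimerise the adduct to the trans-fused ketone.

**Step 23.** Oxidation may occur at the C6 methyl group or at the other allylic CH2, since C5 is shielded by the neighbouring ring-fusion carbon and the gem-dimethyl group. Selenium may also oxidise the position α to the C1 ketone, or the acidic medium may epimerise C8a. Fallback, from 31 back to 32, with the oxygen position fixed by hydroboration and a Wharton transposition: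
- 31 is ketalised with ethylene glycol to F5.
- Hydroboration–oxidation puts hydroxyl on the unsubstituted alkene carbon (alcohol F6).
- Dess–Martin oxidation gives ketone F7.
- Dehydrogenation on the methyl-bearing side with IBX gives the transposed enone F8.
- Nucleophilic epoxidation (H2O2, NaOH) gives epoxy ketone F9.
- Hydrazine hydrate with acetic acid gives the allylic alcohol F10.
- Mild aqueous acid removes the ketal to give 32, which is oxidised to 33 as in the route.

**Step 26.** Addition at the hindered carbonyl may be slow. The organometallic may deprotonate the enone instead, the Lewis-acidic cerium reagent may open the oxirane, or the triethylsilyl group may migrate from oxygen to the carbanion during the exchange. Fallback, from 37 and 34 back to 40, keeping the oxirane out of the union: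
- 37 is added to the methylene enone 34 to give the tertiary allylic alcohol F11.
- Pyridinium chlorochromate ([C5H5NH][CrO3Cl]) transposes it to the enone F12.
- mCPBA epoxidises the exocyclic alkene to F13.
- LiAlH4 opens the oxirane and reduces the enone to the allylic alcohol F14.
- MnO2 reoxidises the allylic alcohol to 40.

**Step 9.** Facial selectivity may be poor if the intrinsic bias of the seven-membered ketone opposes the catalyst, or the ketone may be reduced slowly because both neighbours are hindered. Fallback, from 13 back to 14: substrate-controlled reduction with NaBH4, separation of 14 from its C3 epimer F4, and return of F4 to 13 by Dess–Martin oxidation for another pass.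

## Further compounds

F1 | step 8 | trimethylsilyl enol ether of 10 (C3=C4 double bond, silyloxy on C3) | O1CCOC12[C@]3(C)C=C(O[Si](C)(C)C)C(C)(C)O[C@H]3CCC2
F2 | step 8 | siloxycyclopropane from F1 (cyclopropane across C3–C4, silyloxy on the ring-fusion carbon of the cyclopropane) | O1CCOC12[C@]3(C)C4CC4(O[Si](C)(C)C)C(C)(C)O[C@H]3CCC2
F3 | step 8 | (5aR,9aS)-2,2,5a-trimethyl-5a,7,8,9a-tetrahydro-spiro[1-benzoxepine-6,2'-[1,3]dioxolan]-3(2H)-one with C4=C5 double bond (oxepenone) | O1CCOC12[C@]3(C)C=CC(=O)C(C)(C)O[C@H]3CCC2
F4 | step 9 | (3R,5aR,9aS)-2,2,5a-trimethyloctahydrospiro[1-benzoxepine-6,2'-[1,3]dioxolan]-3-ol (C3 epimer of 14) | O1CCOC12[C@]3(C)CC[C@@H](O)C(C)(C)O[C@H]3CCC2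
F5 | step 23 | ethylene ketal of 31 at C1 | CC=1C[C@@H]2[C@H](CC=1)C3(OCCO3)CCC2(C)C
F6 | step 23 | ketal alcohol from hydroboration of F5 (hydroxyl on the former unsubstituted alkene carbon, epimer mixture) | CC1C[C@@H]2[C@H](CC1O)C3(OCCO3)CCC2(C)C
F7 | step 23 | ketal ketone from F6 | CC1C[C@@H]2[C@H](CC1=O)C3(OCCO3)CCC2(C)C
F8 | step 23 | ketal enone from F7 (2-methyl enone, double bond toward the ring-fusion side) | CC1=C[C@@H]2[C@H](CC1=O)C3(OCCO3)CCC2(C)C
F9 | step 23 | α,β-epoxy ketone from F8 | CC13OC3[C@@H]2[C@H](CC1=O)C4(OCCO4)CCC2(C)C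
F10 | step 23 | ethylene ketal of 32 (allylic alcohol at C5) | CC=1C(O)[C@@H]2[C@H](CC=1)C3(OCCO3)CCC2(C)C
F11 | step 26 | 1,2-adduct of 37 and 34 (tertiary allylic alcohol, exocyclic methylene retained) | CC=1C(O)(CC[C@H]4[C@]5(C)CC[C@H](O[Si](C)(C)C(C)(C)C)C(C)(C)O[C@H]5CC[C@]4(C)O[Si](CC)(CC)CC)[C@@H]2[C@H](CC=1)C(=C)CCC2(C)C
F12 | step 26 | transposed enone from F11 with exocyclic methylene on ring D | CC1=C(CC[C@H]2[C@]3(C)CC[C@H](O[Si](C)(C)C(C)(C)C)C(C)(C)O[C@H]3CC[C@]2(C)O[Si](CC)(CC)CC)[C@@H]2[C@H](CC1=O)C(=C)CCC2(C)C
F13 | step 26 | spiro-oxirane from F12 (oxirane oxygen cis to the ring-fusion hydrogens) | CC1=C(CC[C@H]2[C@]3(C)CC[C@H](O[Si](C)(C)C(C)(C)C)C(C)(C)O[C@H]3CC[C@]2(C)O[Si](CC)(CC)CC)[C@@H]2[C@H](CC1=O)[C@]4(CO4)CCC2(C)C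
F14 | step 26 | allylic alcohol from F13 (ring C carbinol epimers, ring D methyl carbinol in place) | CC1=C(CC[C@H]2[C@]3(C)CC[C@H](O[Si](C)(C)C(C)(C)C)C(C)(C)O[C@H]3CC[C@]2(C)O[Si](CC)(CC)CC)[C@@H]2[C@H](CC1O)[C@@](C)(O)CCC2(C)C
A1 | alternative 1 | cis-fused bis(dimethyl ketal) ketone of rings C and D with a silyloxymethyl group | CC1=C(CO[Si](C)(C)C(C)(C)C)[C@@H]2[C@H](CC1(OC)OC)C(OC)(OC)C(=O)CC2(C)C
A2 | alternative 2 | oxepane–cyclohexane hydroxy lactone (rings A and B plus a temporary lactone) | O=C1C[C@H]2[C@]3(C)CC[C@H](O)C(C)(C)O[C@H]3CC[C@]2(C)O1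
A3 | alternative 3 | cis-fused cycloadduct with ring C allylic silyl ether, ring D ketone and the protected left half | CC1=C(CC[C@H]2[C@]3(C)CC[C@H](O[Si](C)(C)C(C)(C)C)C(C)(C)O[C@H]3CC[C@]2(C)O[Si](C)(C)C)[C@@H]2[C@H](C[C@H]1O[Si](C)(C)C(C)(C)C)C(=O)CCC2(C)C
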